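**Strategy**

Everything rests on the biaryl bond between C2 of the benzofuran ring and C1′ of the resorcinol ring, the carbon flanked by both prenyl-bearing carbons (C2′, C6′) and meta to both oxygens. The key step exploits the acidity of the benzofuran C2–H beside O1: one-pot C2 lithiation, zincation and Negishi coupling with a fully prenylated aryl chloride completes the whole carbon skeleton in one operation, leaving only deprotection. The precursor is 3-chloro-2,4-diprenyl-1,5-bis(methoxymethoxy)benzene; its chloride comes from 5-chlororesorcinol and sits between the only two ring positions that are para to an ether oxygen, so bromination and prenylation go there.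

Key step: step 5

Remark on the chemistry: the target has no stereocentre, and its biaryl axis is not stereogenic because the resorcinol ring is symmetric about it; the compound is achiral and no stereocontrol is needed.

**Route**

Step 1
Reactants: 1 5-chlororesorcinol (5-chlorobenzene-1,3-diol)
Product: 2 1-chloro-3,5-bis(methoxymethoxy)benzene
Conditions: NaH (2.4 equiv), MOMCl (2.4 equiv), DMF, 0 °C → rt
Reagents that add atoms: chloromethyl methyl ether (MOMCl), COCCl
Why: Williamson-type O-alkylation of the bis-phenoxide with MOMCl should give the bis-acetal, which tolerates NBS, organozinc and organolithium reagents and is removed at the end without touching the prenyl groups.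

Step 2
Reactants: 2 1-chloro-3,5-bis(methoxymethoxy)benzene
Product: 3 2,4-dibromo-3-chloro-1,5-bis(methoxymethoxy)benzene
Conditions: NBS (2.1 equiv), MeCN, 0 °C → rt, dark
Reagents that add atoms: N-bromosuccinimide (NBS), O=C1CCC(=O)N1Br
Why: Electrophilic aromatic bromination should occur twice at the two positions that are para to one OMOM and ortho to the other (both next to chlorine), because the position between the two OMOM groups is only ortho-activated and sterically shielded, as is usual for 5-substituted resorcinol diethers.

Step 3
Reactants: 3 2,4-dibromo-3-chloro-1,5-bis(methoxymethoxy)benzene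
Product: 4 3-chloro-1,5-bis(methoxymethoxy)-2,4-bis(3-methylbut-2-en-1-yl)benzene
Conditions: prenylzinc bromide (2.6 equiv, THF solution), Pd(OAc)2 (4 mol%), CPhos (8 mol%), THF, rt
Reagents that add atoms: (3-methylbut-2-en-1-yl)zinc bromide (prenylzinc bromide), CC(C)=CC[Zn]Br
Why: In this linear-selective Negishi allyl–aryl coupling palladium should insert into the two C–Br bonds much faster than into the C–Cl bond, and reductive elimination at the unsubstituted CH2 terminus of the prenyl ligand, favoured further by the crowded aryl group, should give the prenyl and not the reverse-prenyl isomer.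

Step 4
Reactants: 5 benzofuran-6-ol
Product: 6 6-(methoxymethoxy)benzofuran
Conditions: NaH (1.2 equiv), MOMCl (1.2 equiv), DMF, 0 °C → rt
Reagents that add atoms: chloromethyl methyl ether (MOMCl), COCCl
Why: Williamson-type O-alkylation masks the acidic phenol so that the following metalation consumes one equivalent of base at carbon, and it uses the same acetal as the other fragment so that one final operation removes all three.

Step 5
Reactants: 6 6-(methoxymethoxy)benzofuran (1.3 equiv); 4 3-chloro-1,5-bis(methoxymethoxy)-2,4-bis(3-methylbut-2-en-1-yl)benzene (1.0 equiv)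
Product: 9 2-[3,5-bis(methoxymethoxy)-2,6-bis(3-methylbut-2-en-1-yl)phenyl]-6-(methoxymethoxy)benzofuran, via 2-lithio-6-(methoxymethoxy)benzofuran 7 (not isolated), via 6-(methoxymethoxy)benzofuran-2-ylzinc chloride 8 (not isolated)
Conditions: n-BuLi (1.25 equiv), THF, −78 °C; ZnCl2 (1.3 equiv), −78 °C → rt; then 4, XPhos Pd G3 (3 mol%), THF, 65 °C
Reagents that add atoms: none
Why: n-BuLi removes the most acidic proton of 6, C2–H next to the ring oxygen O1, to give 7; ZnCl2 converts it into the non-basic arylzinc 8; Pd(0)/XPhos then inserts into the C–Cl bond of 4, takes up the benzofuranyl group by transmetalation and forms the C2–C1′ bond by reductive elimination. The closest known reaction type is the Negishi coupling of 2-furyl- and 2-benzofuranylzinc halides with ortho,ortho-disubstituted aryl chlorides under dialkylbiarylphosphine–palladium catalysis. No ring is closed and no stereocentre is formed; the product is achiral because the resorcinol ring is symmetric about the new bond. The step needs site selectivity in the metalation, which the higher kinetic acidity of C2–H over the positions ortho to OMOM should secure at −78 °C, and chemoselectivity at palladium, which follows because the chloride is the only carbon–halogen bond left in 4 and the trisubstituted prenyl alkenes should neither insert nor migrate under these mild conditions. The small, flat five-membered nucleophile and the bulky ligand are what should allow coupling at a carbon flanked by two CH2 substituents.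

Step 6
Reactants: 9 2-[3,5-bis(methoxymethoxy)-2,6-bis(3-methylbut-2-en-1-yl)phenyl]-6-(methoxymethoxy)benzofuran
Product: 10 mulberrofuran V
Conditions: conc. HCl (cat.), MeOH, rt → 40 °C
Reagents that add atoms: none
Why: Acid-catalysed transacetalisation in methanol should cleave the three aryl MOM ethers as dimethoxymethane under conditions mild enough that the freed phenols do not add to the prenyl double bonds, releasing the achiral target.

**Compound list**

1 | 5-chlororesorcinol (5-chlorobenzene-1,3-diol) | Oc1cc(O)cc(Cl)c1 | starting material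
2 | 1-chloro-3,5-bis(methoxymethoxy)benzene | COCOc1cc(OCOC)cc(Cl)c1 | intermediate
3 | 2,4-dibromo-3-chloro-1,5-bis(methoxymethoxy)benzene | COCOc1cc(OCOC)c(Br)c(Cl)c1Br | intermediate
4 | 3-chloro-1,5-bis(methoxymethoxy)-2,4-bis(3-methylbut-2-en-1-yl)benzene | COCOc1cc(OCOC)c(CC=C(C)C)c(Cl)c1CC=C(C)C | intermediate
5 | benzofuran-6-ol | Oc1ccc2ccoc2c1 | starting material
6 | 6-(methoxymethoxy)benzofuran | COCOc1ccc2ccoc2c1 | intermediate
7 | 2-lithio-6-(methoxymethoxy)benzofuran (not isolated) | [Li]c1cc2ccc(OCOC)cc2o1 | intermediate
8 | 6-(methoxymethoxy)benzofuran-2-ylzinc chloride (not isolated) | Cl[Zn]c1cc2ccc(OCOC)cc2o1 | intermediate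
9 | 2-[3,5-bis(methoxymethoxy)-2,6-bis(3-methylbut-2-en-1-yl)phenyl]-6-(methoxymethoxy)benzofuran | COCOc1cc(OCOC)c(CC=C(C)C)c(-c2cc3ccc(OCOC)cc3o2)c1CC=C(C)C | intermediate
10 | mulberrofuran V, 2-[3,5-dihydroxy-2,6-bis(3-methylbut-2-en-1-yl)phenyl]benzofuran-6-ol | CC(C)=CCc1c(O)cc(O)c(CC=C(C)C)c1-c1cc2ccc(O)cc2o1 | target

**Count**

Total step count: 6. Longest linear sequence: 5 steps (steps 1, 2, 3, 5, 6).

**Steps most likely to fail**

Step 5. Transmetalation and reductive elimination at the doubly ortho-substituted arylpalladium centre may be slower than loss of the heteroarylzinc reagent to protonation and homocoupling. The fallback sets out from 4 and comes back at 9, and it closes the furan ring only after the bond is made. Commercial 2,4-dihydroxybenzaldehyde is alkylated selectively at the non-chelated 4-hydroxyl (MOMCl, K2CO3, acetone) to 2-hydroxy-4-(methoxymethoxy)benzaldehyde F1. The Bestmann–Ohira reagent (K2CO3, MeOH) then homologates F1 to 2-ethynyl-5-(methoxymethoxy)phenol F2. A copper-free Sonogashira coupling of F2 with chloride 4 (PdCl2(MeCN)2, XPhos, Cs2CO3, MeCN, 80 °C) uses the slimmest possible carbon nucleophile and should give 2-{[3,5-bis(methoxymethoxy)-2,6-bis(3-methylbut-2-en-1-yl)phenyl]ethynyl}-5-(methoxymethoxy)phenol F3. The phenoxide of F3 should add to the alkyne (5-endo-dig, in the same pot or with catalytic CuI) to give 9.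

Step 3. The double coupling may stall after the first prenyl group, and protodebromination or bond formation at the substituted allyl terminus may compete at C–Br positions wedged between chlorine and OMOM. The fallback sets out from 3 and comes back at 4, and replaces catalysis by stepwise halogen–metal exchange. i-PrMgCl·LiCl (THF, −15 °C) exchanges one bromine; the arylmagnesium next to chlorine is stable and should not form an aryne. Transmetalation with CuBr·SMe2 and SN2 alkylation with prenyl bromide should give 2-bromo-3-chloro-1,5-bis(methoxymethoxy)-4-(3-methylbut-2-en-1-yl)benzene F4. The same sequence on F4 gives 4.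

Step 6. Acid may promote addition of a freed phenolic hydroxyl across the neighbouring prenyl double bond (chroman formation) in competition with acetal cleavage. The fallback sets out from 1 and 5 and comes back at 10, carrying silyl ethers so that the end game is fluoride and not acid.
- 1 is silylated (TBSCl, imidazole, DMF) to 1-chloro-3,5-bis(tert-butyldimethylsilyloxy)benzene F5.
- F5 is dibrominated with NBS to 2,4-dibromo-3-chloro-1,5-bis(tert-butyldimethylsilyloxy)benzene F6.
- F6 is prenylated as in step 3 to 3-chloro-1,5-bis(tert-butyldimethylsilyloxy)-2,4-bis(3-methylbut-2-en-1-yl)benzene F7.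
- 5 is silylated to 6-(tert-butyldimethylsilyloxy)benzofuran F8.
- F8 is lithiated with n-BuLi to 2-lithio-6-(tert-butyldimethylsilyloxy)benzofuran F9 and zincated to 6-(tert-butyldimethylsilyloxy)benzofuran-2-ylzinc chloride F10.
- F10 is coupled with F7 as in step 5 to 2-[3,5-bis(tert-butyldimethylsilyloxy)-2,6-bis(3-methylbut-2-en-1-yl)phenyl]-6-(tert-butyldimethylsilyloxy)benzofuran F11.
- TBAF buffered with AcOH (THF, 0 °C) should then give 10.

**Further compounds**

F1 | step 5 | 2-hydroxy-4-(methoxymethoxy)benzaldehyde | COCOc1ccc(C=O)c(O)c1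
F2 | step 5 | 2-ethynyl-5-(methoxymethoxy)phenol | COCOc1ccc(C#C)c(O)c1
F3 | step 5 | 2-{[3,5-bis(methoxymethoxy)-2,6-bis(3-methylbut-2-en-1-yl)phenyl]ethynyl}-5-(methoxymethoxy)phenol | COCOc1ccc(C#Cc2c(CC=C(C)C)c(OCOC)cc(OCOC)c2CC=C(C)C)c(O)c1
F4 | step 3 | 2-bromo-3-chloro-1,5-bis(methoxymethoxy)-4-(3-methylbut-2-en-1-yl)benzene | COCOc1cc(OCOC)c(CC=C(C)C)c(Cl)c1Br
F5 | step 6 | 1-chloro-3,5-bis(tert-butyldimethylsilyloxy)benzene | CC(C)(C)[Si](C)(C)Oc1cc(O[Si](C)(C)C(C)(C)C)cc(Cl)c1
F6 | step 6 | 2,4-dibromo-3-chloro-1,5-bis(tert-butyldimethylsilyloxy)benzene | CC(C)(C)[Si](C)(C)Oc1cc(O[Si](C)(C)C(C)(C)C)c(Br)c(Cl)c1Br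
F7 | step 6 | 3-chloro-1,5-bis(tert-butyldimethylsilyloxy)-2,4-bis(3-methylbut-2-en-1-yl)benzene | CC(C)(C)[Si](C)(C)Oc1cc(O[Si](C)(C)C(C)(C)C)c(CC=C(C)C)c(Cl)c1CC=C(C)C
F8 | step 6 | 6-(tert-butyldimethylsilyloxy)benzofuran | CC(C)(C)[Si](C)(C)Oc1ccc2ccoc2c1
F9 | step 6 | 2-lithio-6-(tert-butyldimethylsilyloxy)benzofuran | [Li]c1cc2ccc(O[Si](C)(C)C(C)(C)C)cc2o1
F10 | step 6 | 6-(tert-butyldimethylsilyloxy)benzofuran-2-ylzinc chloride | Cl[Zn]c1cc2ccc(O[Si](C)(C)C(C)(C)C)cc2o1
F11 | step 6 | 2-[3,5-bis(tert-butyldimethylsilyloxy)-2,6-bis(3-methylbut-2-en-1-yl)phenyl]-6-(tert-butyldimethylsilyloxy)benzofuran | CC(C)(C)[Si](C)(C)Oc1cc(O[Si](C)(C)C(C)(C)C)c(CC=C(C)C)c(-c2cc3ccc(O[Si](C)(C)C(C)(C)C)cc3o2)c1CC=C(C)C
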